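## Structural features

Hierochin B is an 8–5′-type neolignan built on a 2,3-dihydrobenzofuran. Benzene ring A is fused through C3a–C7a to the five-membered oxygen ring B (O1, C2, C3), and C2 carries a 3,4-dimethoxyphenyl group (ring C). Ring A holds a methoxy group at C7, next to the ring oxygen, and an (E)-3-hydroxyprop-1-enyl chain at C5, para to O1; C3 carries a hydroxymethyl group. The only stereocentres are C2 (S) and C3 (R), which are neighbours in ring B with the aryl and hydroxymethyl groups trans. The fragile points are the C2–O1 bond (a benzylic aryl ether that the electron-rich ring C helps to ionise under acid), the cinnamyl alcohol (sensitive to acid and oxidants) and the two electron-rich arenes. In any intermediate with a carbonyl group on C3, C3–H becomes acidic and O1 becomes a β-leaving group. The skeleton is easy to reach; the real difficulty is the absolute configuration of the C2/C3 pair, since the trans relation alone can be reached by equilibration but the absolute sense cannot. The feature used here is that C2 and C3 are the two carbons of the C2=C3 enol-ether bond of a planar benzofuran, so adding the aryl group to C2 and a carbon substituent to C3 from opposite faces creates both centres and their trans relation in one event.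

## Logic of the disconnections

**18 ⇒ 17 ⇒ 16.** The Cα=Cβ bond of the C5 side chain of 18 is cut, after adjusting the alcohol to the ester of 17, which leads back to 16 and a two-carbon ylide. The cinnamyl alcohol is the most sensitive part of 18 and is therefore made last. The gain is that the C5 substituent shrinks to one formyl carbon that can be carried in masked form from the start. The forward steps must give the E alkene in the presence of a free primary alcohol and must reduce the ester 1,2 only.

**16 ⇒ 15 ⇒ 14 ⇒ 13 ⇒ 12.** The formyl group of 16 is returned to the acetal of 15. The C3 hydroxymethyl carbon is traced through the aldehyde 14 to the exocyclic C=C bond of 13, and by shifting that bond one position outwards to the allyl group of 12. The reason is that an allyl unit is what the key step can deliver to C3; the two surplus carbons are the price. The gain is a C3 substituent that is an inert hydrocarbon during the organometallic steps. The forward steps must stop the isomerisation after one shift without touching C3–H, must cleave the alkene without oxidising two electron-rich arenes, and must reduce 14 at once because its C3–H is acidic and O1 is a β-leaving group.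

**12 ⇒ 11.** The C2–H bond of 12 is replaced by the C2–B bond of 11, because boron is what the migration leaves at C2. Nothing is gained in size, but the intermediate connects to a three-component assembly. The forward step must replace boron by hydrogen with retention; inversion would give the cis series.

**11 ⇒ 10 ⇒ 9 + 7 + 8.** The C3–CH2 bond to the allyl group and the C2–aryl bond are cut and ring B is returned to the aromatic state. This is the strategic cut: it removes both stereocentres at once and leaves three flat, achiral pieces, namely 9 (from 6), 7 and 8. The forward step must select one face of C3 through a chiral catalyst and must move the aryl group from boron to C2 on the opposite face.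

**9 ⇒ 6 ⇒ 5.** The C2–Li bond of 9 goes back to C2–H of 6, and the acetal of 6 to the aldehyde of 5. The acetal is there only because the formyl group would not survive the organolithium. The forward steps need C2-selective deprotonation and an acetal that lasts until step 7.

**5 ⇒ 4 ⇒ 3 ⇒ 1 + 2.** The O1–C2 bond of the furan and the C3a–C3 bond are cut, which gives 1, already carrying the whole substitution pattern of ring A, and the two-carbon unit 2. The forward steps are a cross-coupling at the iodide and a 5-endo ring closure of the phenol onto the alkyne.

## Other disconnections considered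

**Alternative 1:** The cut is the O1–C2 bond. In the forward sense the phenol A1, which already holds the C3 stereocentre and a CH2 group at the future C2, would be treated with DDQ. Hydride abstraction from that methylene, made possible by the dimethoxyphenyl ring, would give a benzylic cation that the ortho phenol oxygen captures to form A2 with the aryl group trans to the silyloxymethyl arm.
- In its favour: only C3 has to be set by an external chiral controller, and C2 follows the ring's own kinetic and thermodynamic preference. The ring closure belongs to a well-precedented reaction class, so on mechanistic security this plan is the better of the two.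
- Against it here: DDQ must distinguish the intended methylene from the free electron-rich phenol, the tertiary benzylic C3–H and the product, which can be dehydrogenated to the benzofuran. The C5 ester is needed to tame ring A and must then be taken through reduction, oxidation, olefination, reduction and desilylation. A1, a 1,2-diarylpropane with an isolated stereocentre, needs its own asymmetric sequence.
- Comparison: after the key step the two plans are about equal in step count. Before it the chosen plan is shorter, because the skeleton and both stereocentres appear in the fourth step. Structurally, the chosen plan derives the trans relation from a stereospecific anti addition, the alternative from a diastereoselective cation capture.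

**Alternative 2:** The cut removes three bonds of ring A (C3a–C7a, C4–C5, C6–C7). In the forward sense the silicon-tethered diyne A3 and the enyne A4 would cyclotrimerise on Cp*RuCl(cod) to give A5, in which ring A is formed together with a six-membered siloxane ring. Oxidation of the aryl–silicon bond to the phenol (Tamao type) and ring closure at C2 with inversion would then give ring B.
- In its favour: the plan is highly convergent. Ring A is born with the C7 methoxy group and the complete protected C5 side chain, so the chain-building steps at the end of the chosen route are not needed; on this point the alternative is the better plan. The tether decides which alkyne carbons join and doubles as the latent phenol oxygen. Alkyne cyclotrimerisation is a known reaction type, so its key step is at least the equal of the chosen one in precedent.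
- Against it here: both stereocentres must be made beforehand in an acyclic precursor, and C2 must later be inverted by displacement at an electron-rich benzylic carbinol, where ionisation can leak stereochemistry. A3 contains a silyl-substituted ynol ether, a sensitive unit. The insertion of A4 must place the chain at C5 and not at C6.
- Comparison: ring A is commercially available in the chosen plan and is built from scratch here, so the total step count would be clearly higher.

**Alternative 3:** The cut is C3a–C4 and C7–C7a. In the forward sense A6, the trimethylsilyl ketene acetal of a trans-4,5-disubstituted butyrolactone, would add to the pyrone A7 in a Diels–Alder reaction; loss of CO2 and of trimethylsilanol would aromatise the adduct to A8.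
- In its favour: both stereocentres are set in a trans-disubstituted lactone, a class for which reliable asymmetric methods exist and in which trans is the stable arrangement. They are not involved in the bond-forming events of the key step, and the regiochemistry follows from the polarity of both partners. The key step carries no stereochemical risk, which makes it the better of the two on that point.
- Against it here: ring A arrives with bromine at C7 and an ester at C5. This costs a C–O coupling next to the ring oxygen and the same ester-to-chain sequence as in alternative 1. A6 is hydrolytically labile, and the thermal cascade needs forcing conditions.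
- Comparison: the chosen plan takes ring A ready-made and creates both stereocentres in one step, whereas this plan needs a multi-step lactone synthesis before its key step and more adjustments after it.

Key step: step 4

**Remarks on the chemistry (assumptions)**
- The BINAP enantiomer is chosen to direct the allyl group to the face of C3 that leads to (2S,3S)-11.
- 13 is drawn as the E isomer; a share of Z isomer is of no consequence, because the double bond is cleaved in step 7.
- 11 to 14 carry the descriptors (2S,3S) and 15 to 18 (2S,3R), although the spatial arrangement is the same throughout; only the CIP priority of the C3 substituent changes. Replacing boron in 11 by hydrogen with retention maps directly onto the target configuration.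

## Route

Step 1
Reactants: 1 5-iodovanillin (4-hydroxy-3-iodo-5-methoxybenzaldehyde); 2 trimethylsilylacetylene
Product: 3 4-hydroxy-3-methoxy-5-[(trimethylsilyl)ethynyl]benzaldehyde
Conditions: PdCl2(PPh3)2 (2 mol%), CuI (4 mol%), Et3N, THF, rt
Reagents that add atoms: none
Why: Sonogashira coupling of an aryl iodide, which should proceed at room temperature with the free phenol in place; the silyl cap prevents double coupling and slows premature cyclisation.

Step 2
Reactants: 3 4-hydroxy-3-methoxy-5-[(trimethylsilyl)ethynyl]benzaldehyde
Product: 5 7-methoxybenzofuran-5-carbaldehyde, via desilylated alkynylphenol 4 (not isolated)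
Conditions: CuI (10 mol%), Et3N/EtOH (1:1), 75 °C
Reagents that add atoms: none
Why: Basic ethanol should cleave the alkynyl–silicon bond, and monovalent copper then activates the terminal alkyne for 5-endo-dig hydroalkoxylation by the ortho phenoxide; aromatisation to the benzofuran drives the closure.

Step 3
Reactants: 5 7-methoxybenzofuran-5-carbaldehyde
Product: 6 5-(dimethoxymethyl)-7-methoxybenzofuran
Conditions: HC(OMe)3, p-TsOH·H2O (1 mol%), MeOH, rt; Et3N quench
Reagents that add atoms: trimethyl orthoformate, COC(OC)OC; methanol, CO
Why: Acid-catalysed acetalisation, with the orthoformate removing the water; the acetal protects the formyl carbon against n-BuLi and is purified on base-washed silica because it is acid-labile.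

Step 4
Reactants: 6 5-(dimethoxymethyl)-7-methoxybenzofuran; 7 2-(3,4-dimethoxyphenyl)-4,4,5,5-tetramethyl-1,3,2-dioxaborolane; 8 allyl acetate
Product: 11 2-[(2S,3S)-3-allyl-2-(3,4-dimethoxyphenyl)-5-(dimethoxymethyl)-7-methoxy-2,3-dihydrobenzofuran-2-yl]-4,4,5,5-tetramethyl-1,3,2-dioxaborolane, via lithiated benzofuran 9 (not isolated), via lithium boronate complex 10 (not isolated)
Conditions: n-BuLi, THF, −78 °C; 7, −78 °C → rt; then Pd2(dba)3 (2.5 mol%), BINAP (6 mol%, its enantiomer chosen for (2S,3S)-11), 8, THF, rt
Reagents that add atoms: none
Why: Proposed new method: C2 lithiation of 6 and addition to the boron of 7 give the tetracoordinate boronate 10, in which the B–C2 bond and O1 make C3 an electron-rich enol-ether carbon that attacks a terminal carbon of the cationic π-allylpalladium complex (from 8, the zerovalent palladium of Pd2(dba)3 and the bisphosphine) on the allyl face away from the metal. As the C3–CH2 bond forms, C2 becomes electron-poor and the 3,4-dimethoxyphenyl group shifts from boron to C2 on the face opposite to the incoming allyl group, so that allyl and aryl end up anti and boron stays cis to allyl. The closest known reaction type is the enantioselective palladium-catalysed three-component coupling of indol-2-yl boronate complexes with allylic acetates, together with electrophile-triggered 1,2-migrations of furan-2-yl and benzofuran-2-yl boronates; the transfer to a benzofuran with the dearomatised boronic ester kept is the untested part. No ring is closed; ring B is dearomatised. C3 is controlled by the chiral ligand on palladium, which distinguishes the two faces of the flat nucleophile in the outer-sphere attack, and C2 is controlled relative to C3 by the stereospecific antiperiplanar migration. The step needs attack through C3 and not transmetalation of an aryl or benzofuranyl group to palladium; the chelating bisphosphine, which leaves no free site on the cationic allyl complex, and the polarisation of C2=C3 by O1 and boron should secure this. The acetal and the methoxy groups are spectators, and the electron-rich aryl group should migrate readily.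

Step 5
Reactants: 11 2-[(2S,3S)-3-allyl-2-(3,4-dimethoxyphenyl)-5-(dimethoxymethyl)-7-methoxy-2,3-dihydrobenzofuran-2-yl]-4,4,5,5-tetramethyl-1,3,2-dioxaborolane
Product: 12 (2S,3S)-3-allyl-2-(3,4-dimethoxyphenyl)-5-(dimethoxymethyl)-7-methoxy-2,3-dihydrobenzofuran
Conditions: Bu4NF·3H2O (1.5 equiv), toluene, rt → 45 °C
Reagents that add atoms: none
Why: Fluoride-promoted protodeboronation of a tertiary benzylic boronic ester; the fluoroborate should be protonated at carbon by boron-associated water on the face that held boron (front-side substitution, retention), so that C2–H is cis to the allyl group and the aryl group stays trans, while C3 is not touched.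

Step 6
Reactants: 12 (2S,3S)-3-allyl-2-(3,4-dimethoxyphenyl)-5-(dimethoxymethyl)-7-methoxy-2,3-dihydrobenzofuran
Product: 13 (2S,3S)-2-(3,4-dimethoxyphenyl)-5-(dimethoxymethyl)-7-methoxy-3-[(E)-prop-1-enyl]-2,3-dihydrobenzofuran
Conditions: RuHCl(CO)(PPh3)3 (5 mol%), toluene, 80 °C
Reagents that add atoms: none
Why: Ruthenium hydride alkene isomerisation by hydrometalation and β-hydride elimination; the terminal alkene should move one position to the internal alkene and stop there, because re-insertion into a 1,2-disubstituted alkene beside the hindered tertiary C3 is slow, so C3–H and the stereocentre are not involved.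

Step 7
Reactants: 13 (2S,3S)-2-(3,4-dimethoxyphenyl)-5-(dimethoxymethyl)-7-methoxy-3-[(E)-prop-1-enyl]-2,3-dihydrobenzofuran
Product: 16 (2S,3R)-2-(3,4-dimethoxyphenyl)-3-(hydroxymethyl)-7-methoxy-2,3-dihydrobenzofuran-5-carbaldehyde, via C3 carbaldehyde 14 (not isolated), via hydroxymethyl acetal 15 (not isolated)
Conditions: O3, CH2Cl2/MeOH, Sudan Red 7B (indicator), −78 °C; NaBH4, −78 → 0 °C; acetone; then 1 M HCl, THF, rt
Reagents that add atoms: ozone, [O-][O+]=O; water, O
Why: Ozonolysis of the disubstituted alkene should outrun attack on the methoxyarenes when the end point is read from the dye, and borohydride added cold reduces 14 to 15 before the α-aryl β-aryloxy aldehyde can epimerise or open ring B. After the excess hydride is destroyed, dilute acid hydrolyses the very labile para-alkoxybenzaldehyde dimethyl acetal without ionising C2–O1.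

Step 8
Reactants: 16 (2S,3R)-2-(3,4-dimethoxyphenyl)-3-(hydroxymethyl)-7-methoxy-2,3-dihydrobenzofuran-5-carbaldehyde
Product: 17 ethyl (E)-3-[(2S,3R)-2-(3,4-dimethoxyphenyl)-3-(hydroxymethyl)-7-methoxy-2,3-dihydrobenzofuran-5-yl]prop-2-enoate
Conditions: Ph3P=CHCO2Et, toluene, 60 °C
Reagents that add atoms: ethyl (triphenylphosphoranylidene)acetate, CCOC(=O)C=P(c1ccccc1)(c1ccccc1)c1ccccc1
Why: Wittig olefination with a stabilised ylide, which should give the E cinnamate from an aryl aldehyde under neutral conditions that leave the free alcohol and the C2–O1 bond alone.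

Step 9
Reactants: 17 ethyl (E)-3-[(2S,3R)-2-(3,4-dimethoxyphenyl)-3-(hydroxymethyl)-7-methoxy-2,3-dihydrobenzofuran-5-yl]prop-2-enoate
Product: 18 Hierochin B, (E)-3-[(2S,3R)-2-(3,4-dimethoxyphenyl)-3-(hydroxymethyl)-7-methoxy-2,3-dihydrobenzofuran-5-yl]prop-2-en-1-ol
Conditions: i-Bu2AlH (3.5 equiv), CH2Cl2, −78 → 0 °C; aqueous potassium sodium tartrate work-up
Reagents that add atoms: none
Why: 1,2-Reduction of the unsaturated ester to the allylic alcohol; the first equivalent is consumed by the free hydroxyl group, the low temperature avoids conjugate reduction, and the non-acidic work-up preserves the cinnamyl alcohol and the benzylic ether.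

## Compound list

1 | 5-iodovanillin (4-hydroxy-3-iodo-5-methoxybenzaldehyde) | COc1cc(C=O)cc(I)c1O | starting material
2 | trimethylsilylacetylene | C#C[Si](C)(C)C | starting material
3 | 4-hydroxy-3-methoxy-5-[(trimethylsilyl)ethynyl]benzaldehyde | COc1cc(C=O)cc(C#C[Si](C)(C)C)c1O | intermediate
4 | 3-ethynyl-4-hydroxy-5-methoxybenzaldehyde | COc1cc(C=O)cc(C#C)c1O | intermediate (not isolated)
5 | 7-methoxybenzofuran-5-carbaldehyde | COc1cc(C=O)cc2ccoc12 | intermediate
6 | 5-(dimethoxymethyl)-7-methoxybenzofuran | COC(OC)c1cc(OC)c2occc2c1 | intermediate
7 | 2-(3,4-dimethoxyphenyl)-4,4,5,5-tetramethyl-1,3,2-dioxaborolane | COc1ccc(B2OC(C)(C)C(C)(C)O2)cc1OC | starting material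
8 | allyl acetate | CC(=O)OCC=C | starting material
9 | [5-(dimethoxymethyl)-7-methoxybenzofuran-2-yl]lithium | [Li]c1cc2cc(C(OC)OC)cc(OC)c2o1 | intermediate (not isolated)
10 | lithium [5-(dimethoxymethyl)-7-methoxybenzofuran-2-yl](3,4-dimethoxyphenyl)(pinacolato)borate | [Li+].COc1ccc([B-]2(c3cc4cc(C(OC)OC)cc(OC)c4o3)OC(C)(C)C(C)(C)O2)cc1OC | intermediate (not isolated)
11 | 2-[(2S,3S)-3-allyl-2-(3,4-dimethoxyphenyl)-5-(dimethoxymethyl)-7-methoxy-2,3-dihydrobenzofuran-2-yl]-4,4,5,5-tetramethyl-1,3,2-dioxaborolane (aryl and allyl anti) | COc1ccc([C@@]2(B4OC(C)(C)C(C)(C)O4)Oc3c(OC)cc(C(OC)OC)cc3[C@@H]2CC=C)cc1OC | intermediate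
12 | (2S,3S)-3-allyl-2-(3,4-dimethoxyphenyl)-5-(dimethoxymethyl)-7-methoxy-2,3-dihydrobenzofuran | COc1ccc([C@H]2Oc3c(OC)cc(C(OC)OC)cc3[C@@H]2CC=C)cc1OC | intermediate
13 | (2S,3S)-2-(3,4-dimethoxyphenyl)-5-(dimethoxymethyl)-7-methoxy-3-[(E)-prop-1-enyl]-2,3-dihydrobenzofuran | COc1ccc([C@H]2Oc3c(OC)cc(C(OC)OC)cc3[C@@H]2/C=C/C)cc1OC | intermediate
14 | (2S,3S)-2-(3,4-dimethoxyphenyl)-5-(dimethoxymethyl)-7-methoxy-2,3-dihydrobenzofuran-3-carbaldehyde | COc1ccc([C@H]2Oc3c(OC)cc(C(OC)OC)cc3[C@@H]2C=O)cc1OC | intermediate (not isolated)
15 | [(2S,3R)-2-(3,4-dimethoxyphenyl)-5-(dimethoxymethyl)-7-methoxy-2,3-dihydrobenzofuran-3-yl]methanol | COc1ccc([C@H]2Oc3c(OC)cc(C(OC)OC)cc3[C@@H]2CO)cc1OC | intermediate (not isolated)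
16 | (2S,3R)-2-(3,4-dimethoxyphenyl)-3-(hydroxymethyl)-7-methoxy-2,3-dihydrobenzofuran-5-carbaldehyde | COc1ccc([C@H]2Oc3c(OC)cc(C=O)cc3[C@@H]2CO)cc1OC | intermediate
17 | ethyl (E)-3-[(2S,3R)-2-(3,4-dimethoxyphenyl)-3-(hydroxymethyl)-7-methoxy-2,3-dihydrobenzofuran-5-yl]prop-2-enoate | COc1ccc([C@H]2Oc3c(OC)cc(/C=C/C(=O)OCC)cc3[C@@H]2CO)cc1OC | intermediate
18 | Hierochin B | COc1ccc([C@H]2Oc3c(OC)cc(/C=C/CO)cc3[C@@H]2CO)cc1OC | target

## Step count and least certain steps

Total step count: 9. Longest linear sequence: 9 steps (1 to 18); 7 and 8 are purchased and enter at step 4.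

**Step 4 (key step, proposed new method).**
- What may go wrong: poor facial selectivity at C3; transfer of an aryl or benzofuranyl group from boron to palladium, leading to simple allyl–aryl coupling; incomplete or misdirected lithiation, since C6 lies between two directing groups. The reason is that the indole precedent differs from a benzofuran in nucleophilicity at C3 and in the stability of the dearomatised product.
- Fallback by known chemistry, setting out from 1 and coming back at 15:
  - 1 is O-alkylated with 3,4-dimethoxybenzyl chloride (K2CO3, DMF) to 4-[(3,4-dimethoxybenzyl)oxy]-3-iodo-5-methoxybenzaldehyde F1.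
  - Acetalisation as in step 3 gives the dimethyl acetal 2-[(3,4-dimethoxybenzyl)oxy]-5-(dimethoxymethyl)-1-iodo-3-methoxybenzene F2.
  - Palladium-catalysed coupling of the aryl iodide with ethyl diazoacetate (Pd(PPh3)4, Ag2CO3, Et3N, toluene) gives ethyl 2-diazo-2-{2-[(3,4-dimethoxybenzyl)oxy]-5-(dimethoxymethyl)-3-methoxyphenyl}acetate F3.
  - The chiral dirhodium tetracarboxylate Rh2(R-PTTL)4 (antipode if the sense of induction requires it) effects enantioselective intramolecular 1,5 C–H insertion into the benzylic ether methylene, giving the cis ester ethyl (2S,3R)-2-(3,4-dimethoxyphenyl)-5-(dimethoxymethyl)-7-methoxy-2,3-dihydrobenzofuran-3-carboxylate F4.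
  - NaOEt in EtOH epimerises C3 to the trans ester ethyl (2S,3S)-2-(3,4-dimethoxyphenyl)-5-(dimethoxymethyl)-7-methoxy-2,3-dihydrobenzofuran-3-carboxylate F5.
  - LiAlH4 in THF at 0 °C reduces the ester to 15, which is taken through the acid stage of step 7 to 16.

**Step 5.**
- What may go wrong: loss of configuration at C2 if the benzylic, oxygen-substituted carbanion separates from boron before it is protonated; protonation from the less hindered face would then give the cis series. Ring opening by loss of the aryloxide from the boronate is a further possibility.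
- Fallback, setting out from 11 and coming back at 16; it replaces stereoretentive control by thermodynamic control:
  - The protodeboronation is run without regard to fidelity at C2. 12 is carried through steps 6 and 7 together with its C2 epimer, the cis allyl compound (2R,3S)-3-allyl-2-(3,4-dimethoxyphenyl)-5-(dimethoxymethyl)-7-methoxy-2,3-dihydrobenzofuran F6.
  - On the way the epimer passes through the cis propenyl compound F7, the cis C3 carbaldehyde F8 and the cis hydroxymethyl acetal F9 to the cis hydroxy aldehyde F10.
  - The mixture of 16 and F10 is treated with CF3CO2H in CH2Cl2 at 0 °C. This should ionise the C2–O1 bond, which is benzylic to ring C and has a para-formyl phenoxide as leaving group; reclosure should favour the 2,3-trans isomer 16. C3 takes no part, so the enantiomeric purity set in step 4 is kept.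

**Step 6.**
- What may go wrong: migration of the double bond beyond the propenyl stage into conjugation with ring A, which destroys C3 and can end in the aromatic benzofuran; or an incomplete shift. The reason is that the exocyclic alkene and the benzofuran are thermodynamic sinks.
- Fallback, setting out from 12 and coming back at 15; it is a one-carbon degradation without isomerisation:
  - 12 is ozonised (O3, CH2Cl2, −78 °C, indicator; PPh3) to 2-[(2S,3S)-2-(3,4-dimethoxyphenyl)-5-(dimethoxymethyl)-7-methoxy-2,3-dihydrobenzofuran-3-yl]acetaldehyde F11.
  - Condensation with piperidine (4 Å molecular sieves, toluene, rt) gives the enamine 1-{(E)-2-[(2S,3S)-2-(3,4-dimethoxyphenyl)-5-(dimethoxymethyl)-7-methoxy-2,3-dihydrobenzofuran-3-yl]ethenyl}piperidine F12.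
  - Ozonolysis of the enamine double bond at −78 °C, followed by NaBH4 in MeOH in the same flask, gives 15, which continues with the acid stage of step 7.

**Step 7.**
- What may go wrong: over-oxidation of the electron-rich arenes or of the acetal C–H by ozone; epimerisation or E1cB opening of ring B at the stage of 14 if the reduction lags.
- Fallback, setting out from 13 and coming back at 15; dihydroxylation and glycol cleavage replace ozone:
  - OsO4 (cat.) and N-methylmorpholine N-oxide in acetone/H2O give 1-[(2S,3R)-2-(3,4-dimethoxyphenyl)-5-(dimethoxymethyl)-7-methoxy-2,3-dihydrobenzofuran-3-yl]propane-1,2-diol F13 as a mixture at the diol carbons.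
  - NaIO4 in THF/pH 7 buffer at 0 °C cleaves the diol, and NaBH4 added directly gives 15, followed by the acid stage of step 7.

## Further compounds

F1 | step 4 | 4-[(3,4-dimethoxybenzyl)oxy]-3-iodo-5-methoxybenzaldehyde | COc1ccc(COc2c(I)cc(C=O)cc2OC)cc1OC
F2 | step 4 | 2-[(3,4-dimethoxybenzyl)oxy]-5-(dimethoxymethyl)-1-iodo-3-methoxybenzene | COc1ccc(COc2c(I)cc(C(OC)OC)cc2OC)cc1OC
F3 | step 4 | ethyl 2-diazo-2-{2-[(3,4-dimethoxybenzyl)oxy]-5-(dimethoxymethyl)-3-methoxyphenyl}acetate | CCOC(=O)C(=[N+]=[N-])c1cc(C(OC)OC)cc(OC)c1OCc1ccc(OC)c(OC)c1
F4 | step 4 | ethyl (2S,3R)-2-(3,4-dimethoxyphenyl)-5-(dimethoxymethyl)-7-methoxy-2,3-dihydrobenzofuran-3-carboxylate (cis) | COc1ccc([C@H]2Oc3c(OC)cc(C(OC)OC)cc3[C@H]2C(=O)OCC)cc1OC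
F5 | step 4 | ethyl (2S,3S)-2-(3,4-dimethoxyphenyl)-5-(dimethoxymethyl)-7-methoxy-2,3-dihydrobenzofuran-3-carboxylate (trans) | COc1ccc([C@H]2Oc3c(OC)cc(C(OC)OC)cc3[C@@H]2C(=O)OCC)cc1OC
F6 | step 5 | (2R,3S)-3-allyl-2-(3,4-dimethoxyphenyl)-5-(dimethoxymethyl)-7-methoxy-2,3-dihydrobenzofuran (cis) | COc1ccc([C@@H]2Oc3c(OC)cc(C(OC)OC)cc3[C@@H]2CC=C)cc1OC
F7 | step 5 | (2R,3S)-2-(3,4-dimethoxyphenyl)-5-(dimethoxymethyl)-7-methoxy-3-[(E)-prop-1-enyl]-2,3-dihydrobenzofuran (cis) | COc1ccc([C@@H]2Oc3c(OC)cc(C(OC)OC)cc3[C@@H]2/C=C/C)cc1OC
F8 | step 5 | (2R,3S)-2-(3,4-dimethoxyphenyl)-5-(dimethoxymethyl)-7-methoxy-2,3-dihydrobenzofuran-3-carbaldehyde (cis) | COc1ccc([C@@H]2Oc3c(OC)cc(C(OC)OC)cc3[C@@H]2C=O)cc1OC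
F9 | step 5 | [(2R,3R)-2-(3,4-dimethoxyphenyl)-5-(dimethoxymethyl)-7-methoxy-2,3-dihydrobenzofuran-3-yl]methanol (cis) | COc1ccc([C@@H]2Oc3c(OC)cc(C(OC)OC)cc3[C@@H]2CO)cc1OC
F10 | step 5 | (2R,3R)-2-(3,4-dimethoxyphenyl)-3-(hydroxymethyl)-7-methoxy-2,3-dihydrobenzofuran-5-carbaldehyde (cis) | COc1ccc([C@@H]2Oc3c(OC)cc(C=O)cc3[C@@H]2CO)cc1OC
F11 | step 6 | 2-[(2S,3S)-2-(3,4-dimethoxyphenyl)-5-(dimethoxymethyl)-7-methoxy-2,3-dihydrobenzofuran-3-yl]acetaldehyde | COc1ccc([C@H]2Oc3c(OC)cc(C(OC)OC)cc3[C@@H]2CC=O)cc1OC
F12 | step 6 | 1-{(E)-2-[(2S,3S)-2-(3,4-dimethoxyphenyl)-5-(dimethoxymethyl)-7-methoxy-2,3-dihydrobenzofuran-3-yl]ethenyl}piperidine | COc1ccc([C@H]2Oc3c(OC)cc(C(OC)OC)cc3[C@@H]2/C=C/N2CCCCC2)cc1OC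
F13 | step 7 | 1-[(2S,3R)-2-(3,4-dimethoxyphenyl)-5-(dimethoxymethyl)-7-methoxy-2,3-dihydrobenzofuran-3-yl]propane-1,2-diol (mixture at the diol carbons) | COc1ccc([C@H]2Oc3c(OC)cc(C(OC)OC)cc3[C@@H]2C(O)C(C)O)cc1OC
A1 | alternative 1 | methyl 3-[(2R)-1-(tert-butyldimethylsilyloxy)-3-(3,4-dimethoxyphenyl)propan-2-yl]-4-hydroxy-5-methoxybenzoate | COC(=O)c1cc(OC)c(O)c(c1)[C@@H](Cc1ccc(OC)c(OC)c1)CO[Si](C)(C)C(C)(C)C
A2 | alternative 1 | methyl (2S,3R)-3-(tert-butyldimethylsilyloxymethyl)-2-(3,4-dimethoxyphenyl)-7-methoxy-2,3-dihydrobenzofuran-5-carboxylate | COc1ccc([C@H]2Oc3c(OC)cc(C(=O)OC)cc3[C@@H]2CO[Si](C)(C)C(C)(C)C)cc1OC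
A3 | alternative 2 | {[(1R,2R)-1-(3,4-dimethoxyphenyl)-2-(triisopropylsilyloxymethyl)but-3-yn-1-yl]oxy}(methoxyethynyl)dimethylsilane | COc1ccc([C@H](O[Si](C)(C)C#COC)[C@@H](CO[Si](C(C)C)(C(C)C)C(C)C)C#C)cc1OC
A4 | alternative 2 | triisopropyl{[(E)-pent-2-en-4-yn-1-yl]oxy}silane | C#C/C=C/CO[Si](C(C)C)(C(C)C)C(C)C
A5 | alternative 2 | (3R,4R)-3-(3,4-dimethoxyphenyl)-8-methoxy-1,1-dimethyl-4-(triisopropylsilyloxymethyl)-6-[(E)-3-(triisopropylsilyloxy)prop-1-enyl]-3,4-dihydro-1H-2,1-benzoxasiline | COc1ccc([C@@H]2O[Si](C)(C)c3c(OC)cc(/C=C/CO[Si](C(C)C)(C(C)C)C(C)C)cc3[C@@H]2CO[Si](C(C)C)(C(C)C)C(C)C)cc1OC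
A6 | alternative 3 | {[(4R,5S)-5-(3,4-dimethoxyphenyl)-4-(triisopropylsilyloxymethyl)-4,5-dihydrofuran-2-yl]oxy}trimethylsilane | COc1ccc([C@H]2OC(O[Si](C)(C)C)=C[C@@H]2CO[Si](C(C)C)(C(C)C)C(C)C)cc1OC
A7 | alternative 3 | methyl 3-bromo-2-oxo-2H-pyran-5-carboxylate (methyl 3-bromocoumalate) | COC(=O)C1=COC(=O)C(Br)=C1
A8 | alternative 3 | methyl (2S,3R)-7-bromo-2-(3,4-dimethoxyphenyl)-3-(triisopropylsilyloxymethyl)-2,3-dihydrobenzofuran-5-carboxylate | COc1ccc([C@H]2Oc3c(Br)cc(C(=O)OC)cc3[C@@H]2CO[Si](C(C)C)(C(C)C)C(C)C)cc1OC
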